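**Retrosynthetic overview**
1. The ten-membered ring is closed last, by ring-closing metathesis at C5=C6 (2-substituted acrylate plus C7 vinyl group).
2. The 8-hydroxy-17-methyl lactone comes from an 8,17-epoxybutenolide (hydroxyl-directed epoxidation, then reductive opening).
3. Key bond C8–C9: the β-carbon of a tetronic acid triflate is made nucleophilic (Ni/Cr; a β-acyl-vinyl anion, d3 "unsaturated homoenolate") and added to the C9 aldehyde under Felkin–Anh control.
4. C9 itself is attached to C10 as a hydroxymethyl-anion (d1) equivalent by conjugate addition to a 2-methylcyclohexenone. The C1 quaternary centre comes from an auxiliary-controlled Birch reduction–methylation; C2 and C14 from CBS and syn-1,3 reductions.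
5. Ring order: six-membered ring (from an arene), butenolide (made separately from a vinylglycolate), ten-membered ring.

Assumption: the (S)-auxiliary is taken to deliver methyl to the face giving the drawn C1 configuration (chelated-enolate model; otherwise its antipode is used). Carbons carry the briarane numbers of the target (C15 = methyl on C1, C16 = ester carbon, C18 = methyl on C17, C19 = lactone carbonyl, C20 = methyl on C11); β is the ring face of C15, α the opposite face.

**Step 1**
Reactants: 1 2-methoxy-5-methylbenzoic acid; 2 (S)-2-(methoxymethyl)pyrrolidine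
Product: 4 (2-methoxy-5-methylphenyl)[(2S)-2-(methoxymethyl)pyrrolidin-1-yl]methanone, via acid chloride 3 (not isolated)
Conditions: (COCl)2, cat. DMF, CH2Cl2, 0 °C; then 2, Et3N, 0 to 25 °C
Reagents that add atoms: none
Why: Amide formation through the acid chloride (Schotten–Baumann-type acylation) attaches the chiral auxiliary, and no new stereocentre is formed.

**Step 2**
Reactants: 4 the benzamide
Product: 6 [(1R)-2-methoxy-1,5-dimethylcyclohexa-2,5-dien-1-yl][(2S)-2-(methoxymethyl)pyrrolidin-1-yl]methanone, via potassium enolate 5 (not isolated)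
Conditions: K (2.2 equiv), t-BuOH (1 equiv), NH3/THF, −78 °C; then MeI, −78 °C
Reagents that add atoms: iodomethane, CI
Why: Schultz-type asymmetric Birch reduction–alkylation, in which the chelated potassium amide enolate is methylated on the face away from the methoxymethyl arm, sets quaternary C1 (with C15) as one diastereomer while the methoxy and methyl substituents keep the remaining double bonds at C13=C14 and C10=C11.

**Step 3**
Reactants: 6 the dienyl amide
Product: 7 1-[(1R)-2-methoxy-1,5-dimethylcyclohexa-2,5-dien-1-yl]ethan-1-one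
Conditions: MeLi (3 equiv), THF, 0 to 25 °C; then H2O
Reagents that add atoms: methyllithium, [Li]C
Why: Methyllithium adds once to the non-enolisable tertiary amide because the lithium hemiaminal is stabilised by chelation to the methoxymethyl ether (Weinreb-type ketone synthesis), which releases the auxiliary and gives the C2 carbonyl carrying C3.

**Step 4**
Reactants: 7 the methyl ketone; 8 2,3-dibromoprop-1-ene
Product: 10 4-bromo-1-[(1R)-2-methoxy-1,5-dimethylcyclohexa-2,5-dien-1-yl]pent-4-en-1-one, via lithium enolate 9 (not isolated)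
Conditions: lithium diisopropylamide, THF, −78 °C; then 8, −78 to 0 °C
Reagents that add atoms: none
Why: Kinetic enolate alkylation (C3 is the only enolisable position) at the allylic bromide of 8 installs C4 and C5, with the inert vinyl bromide serving as a masked acrylate that is not a Michael acceptor.

**Step 5**
Reactants: 10 the bromo-enone chain ketone
Product: 12 (2S)-2-[(1R)-4-bromo-1-hydroxypent-4-en-1-yl]-2,4-dimethylcyclohex-3-en-1-one, via carbinol enol ether 11 (not isolated)
Conditions: (S)-2-methyl-CBS-oxazaborolidine (20 mol%), catecholborane, toluene, −78 °C; then 1 M HCl, THF, 0 °C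
Reagents that add atoms: water, O
Why: Corey–Bakshi–Shibata reduction distinguishes the quaternary (large) from the primary (small) flank so that the (S)-catalyst gives the (2R)-carbinol, and the acidic work-up hydrolyses the methyl enol ether to the C14 ketone, which cannot conjugate through quaternary C1.

**Step 6**
Reactants: 12 the β-hydroxy ketone
Product: 13 (1S,2R)-2-[(1R)-4-bromo-1-hydroxypent-4-en-1-yl]-2,4-dimethylcyclohex-3-en-1-ol
Conditions: Et2BOMe, NaBH4, THF/MeOH (4:1), −78 °C; then MeOH co-evaporation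
Reagents that add atoms: none
Why: Narasaka–Prasad reduction, in which external hydride attacks the boron chelate between the C2 hydroxyl and the C14 ketone, gives the syn-1,3-diol, that is the 14α-hydroxyl cis to the C2 side chain.

**Step 7**
Reactants: 13 the syn-diol
Product: 14 the 2,14-diacetate of 13
Conditions: Ac2O, DMAP, pyridine, 25 to 40 °C
Reagents that add atoms: acetic anhydride, CC(=O)OC(C)=O
Why: DMAP-catalysed acetylation installs the C2 and C14 acetates of the target on the two hindered secondary alcohols without creating a stereocentre.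

**Step 8**
Reactants: 14 the diacetate
Product: 15 the C12 enone (2-methylcyclohex-2-enone with C12=O and C10=C11, 14α-acetoxy, 1β-methyl, 1α-[(1R)-1-acetoxy-4-bromopent-4-enyl])
Conditions: CrO3, 3,5-dimethylpyrazole, CH2Cl2, −20 °C
Reagents that add atoms: chromium trioxide, O=[Cr](=O)=O
Why: Chromium-mediated allylic oxidation attacks the only ring allylic methylene, C12 (C1 is quaternary), and gives the 2-methylcyclohexenone acceptor without touching a stereocentre.

**Step 9**
Reactants: 15 the enone
Product: 18 the 12β-alcohol carrying 10β-CH2SiMe2(Oi-Pr) and 11β-methyl, via silyl enol ether 16 (not isolated), via ketone 17 (not isolated)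
Conditions: (i-PrO)Me2SiCH2MgCl, CuBr·SMe2 (20 mol%), TMSCl, THF, −78 to −40 °C; then AcOH/MeOH, −78 °C; then NaBH4, −78 to −20 °C
Reagents that add atoms: (isopropoxydimethylsilyl)methylmagnesium chloride, CC(C)O[Si](C)(C)C[Mg]Cl
Why: Copper-catalysed conjugate addition of the Tamao hydroxymethyl-anion (d1) equivalent enters C10 on the β-face, anti to the cis-disposed C2 chain and C14 acetate on the α-face; kinetic protonation anti to the new pseudoaxial C9 group then gives the 11β-methyl, and in-situ borohydride attack from the same α-face gives the 12β-alcohol before C11 can epimerise or acetate can be eliminated.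

**Step 10**
Reactants: 18 the 12β-alcohol
Product: 19 the 12-O-tert-butyldimethylsilyl ether of 18
Conditions: TBSOTf, 2,6-lutidine, CH2Cl2, 0 °C
Reagents that add atoms: tert-butyldimethylsilyl trifluoromethanesulfonate, CC(C)(C)[Si](C)(C)OS(=O)(=O)C(F)(F)F
Why: Silylation of the only free hydroxyl masks O12 so that it ends up as the free alcohol after the last acetylation.

**Step 11**
Reactants: 19 the silyl ether
Product: 20 the C9 primary alcohol (10β-hydroxymethyl)
Conditions: H2O2 (30%), KF, KHCO3, THF/MeOH, 25 °C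
Reagents that add atoms: hydrogen peroxide, OO
Why: Tamao–Fleming oxidation converts the C9–Si bond into C9–OH with retention and leaves the acetates, the silyl ether and the vinyl bromide intact.

**Step 12**
Reactants: 20 the bromoalkene alcohol
Product: 21 the methyl acrylate (C5(=CH2)–CO2Me)
Conditions: Pd(OAc)2 (5 mol%), PPh3, CO (1 atm), MeOH, Et3N, DMF, 60 °C
Reagents that add atoms: carbon monoxide, [C-]#[O+]; methanol, CO
Why: Palladium-catalysed methoxycarbonylation (oxidative addition of zerovalent palladium to the 2-bromoalkene, CO insertion, methanolysis) creates the C16 methyl ester as the 2-substituted acrylate needed for ring closure.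

**Step 13**
Reactants: 21 the acrylate alcohol
Product: 22 the C9 aldehyde
Conditions: Dess–Martin periodinane, NaHCO3, CH2Cl2, 0 °C
Reagents that add atoms: none
Why: Dess–Martin oxidation of the only free (primary) alcohol gives the aldehyde under non-basic conditions that do not epimerise C10.

**Step 14**
Reactants: 23 methyl (2S)-2-hydroxybut-3-enoate; 24 2-bromopropanoyl bromide
Product: 25 methyl (2S)-2-[(2-bromopropanoyl)oxy]but-3-enoate
Conditions: pyridine, CH2Cl2, 0 °C
Reagents that add atoms: none
Why: O-acylation under mild base leaves the allylic C7 stereocentre untouched, and the configuration at the brominated carbon is irrelevant because it is destroyed in the next step.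

**Step 15**
Reactants: 25 the bromo ester
Product: 26 (5S)-4-hydroxy-3-methyl-5-vinylfuran-2(5H)-one
Conditions: SmI2 (2.2 equiv), THF, −78 to 0 °C; then 1 M HCl
Reagents that add atoms: none
Why: Proposed new method: two equivalents of SmI2 reduce the C–Br bond to a trivalent samarium ester enolate, formed regiospecifically and without base so that the acidic allylic C7–H is not touched, and this enolate acylates the neighbouring methyl ester in a five-membered Dieckmann-type closure to the tetronic acid, the closest known reactions being the SmI2-promoted intramolecular Reformatsky reaction and the zinc-mediated Blaise route to tetronic acids.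

**Step 16**
Reactants: 26 the tetronic acid
Product: 27 (2S)-4-methyl-5-oxo-2-vinyl-2,5-dihydrofuran-3-yl trifluoromethanesulfonate
Conditions: Tf2O, Et3N, CH2Cl2, −78 °C
Reagents that add atoms: trifluoromethanesulfonic anhydride, O=S(=O)(OS(=O)(=O)C(F)(F)F)C(F)(F)F
Why: O-triflation of the vinylogous acid gives the β-triflyloxybutenolide that serves as precursor of the C8 nucleophile, with no change at C7.

**Step 17**
Reactants: 22 the C9 aldehyde; 27 the butenolide triflate
Product: 28 the (9R)-carbinol in which C9 is bonded to C8 of the 3-methyl-5-vinylbutenolide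
Conditions: CrCl2 (6 equiv), NiCl2 (5 mol%), DMF/THF, 25 °C
Reagents that add atoms: none
Why: Nozaki–Hiyama–Kishi coupling, in which zerovalent nickel inserts into the vinyl triflate and transmetalation gives a trivalent vinylchromium, makes the lactone β-carbon C8 (an acceptor position in any butenolide) react as a β-acyl-vinyl anion (d3, unsaturated homoenolate) equivalent that adds only to the aldehyde, and Felkin–Anh control from C10 (quaternary C1 anti to the nucleophile, C11 inside) gives the (9R)-alcohol.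

**Step 18**
Reactants: 28 the butenolide carbinol
Product: 29 the 8,17-epoxide (oxygen cis to the C7 vinyl group)
Conditions: m-CPBA, Na2HPO4, ClCH2CH2Cl, 45 °C
Reagents that add atoms: 3-chloroperbenzoic acid, OOC(=O)c1cccc(Cl)c1
Why: Hydroxyl-directed (Henbest) epoxidation of the tetrasubstituted butenolide alkene, in which A(1,3) strain with the C18 methyl holds H9 in the alkene plane so that the hydrogen-bonded peracid delivers oxygen threo, sets C8 correctly while the acrylate and the vinyl group are too electron-poor or too little substituted to compete.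

**Step 19**
Reactants: 29 the epoxy lactone
Product: 30 the 8,9-diol lactone (tertiary 8-OH, 17-H, C18 methyl cis to 8-OH)
Conditions: SmI2 (2.5 equiv), THF/MeOH, −78 °C
Reagents that add atoms: none
Why: SmI2 reduction of the α,β-epoxy lactone cleaves the C17–O bond and keeps the tertiary C8–O bond, and the samarium enolate is protonated on the face away from the pseudoaxial samarium alkoxide, which puts the C18 methyl cis to the 8-hydroxyl and trans to the bulky C9 branch (also the more stable epimer) while the acrylate is not reduced at this temperature without HMPA.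

**Step 20**
Reactants: 30 the diol
Product: 31 the 9-acetate (2,9,14-triacetate, free tertiary 8-OH, 12-OTBS)
Conditions: Ac2O, DMAP, pyridine, 25 °C
Reagents that add atoms: acetic anhydride, CC(=O)OC(C)=O
Why: DMAP-catalysed acetylation takes the secondary C9 hydroxyl while the tertiary C8 hydroxyl and the silylated O12 do not react.

**Step 21**
Reactants: 31 the acyclic diene
Product: 32 the ten-membered-ring compound (12-O-TBS ether of the target)
Conditions: second-generation Hoveyda–Grubbs catalyst RuCl2(H2IMes)(=CH-C6H4-2-Oi-Pr) (20 mol%), toluene (1 mM), 100 °C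
Reagents that add atoms: none
Why: Ring-closing metathesis between the C7 vinyl group and the 2-substituted acrylate closes the ten-membered ring at C5=C6 with loss of ethene, and the medium ring accommodates only the endocyclic cis olefin, which is the required geometry (ester trans to C7, E by CIP).

**Step 22**
Reactants: 32 the silyl ether
Product: 33 CNP0233742.2 (target)
Conditions: HF·pyridine, pyridine/THF, 0 to 25 °C
Reagents that add atoms: none
Why: Fluoride-mediated desilylation frees the 12β-hydroxyl without touching the three acetates, the methyl ester, the lactone or the tertiary alcohol.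

**Compound list**
1 | 2-methoxy-5-methylbenzoic acid | COc1ccc(C)cc1C(=O)O | starting material
2 | (S)-2-(methoxymethyl)pyrrolidine | COC[C@@H]1CCCN1 | starting material
3 | 2-methoxy-5-methylbenzoyl chloride | COc1ccc(C)cc1C(Cl)=O | intermediate
4 | (2-methoxy-5-methylphenyl)[(2S)-2-(methoxymethyl)pyrrolidin-1-yl]methanone | COc1ccc(C)cc1C(=O)N1CCC[C@H]1COC | intermediate
5 | potassium enolate of the 1,4-dihydrobenzamide | COC1=CCC(C)=CC1=C([O-])N1CCC[C@H]1COC.[K+] | intermediate
6 | [(1R)-2-methoxy-1,5-dimethylcyclohexa-2,5-dien-1-yl][(2S)-2-(methoxymethyl)pyrrolidin-1-yl]methanone | C1=C(C)CC=C(OC)[C@]1(C)C(=O)N2CCC[C@H]2COC | intermediate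
7 | 1-[(1R)-2-methoxy-1,5-dimethylcyclohexa-2,5-dien-1-yl]ethan-1-one | C1=C(C)CC=C(OC)[C@]1(C)C(C)=O | intermediate
8 | 2,3-dibromoprop-1-ene | C=C(Br)CBr | starting material
9 | lithium enolate of 7 | C1=C(C)CC=C(OC)[C@]1(C)C(=C)[O-].[Li+] | intermediate
10 | 4-bromo-1-[(1R)-2-methoxy-1,5-dimethylcyclohexa-2,5-dien-1-yl]pent-4-en-1-one | C1=C(C)CC=C(OC)[C@]1(C)C(=O)CCC(Br)=C | intermediate
11 | (1R)-4-bromo-1-[(1S)-2-methoxy-1,5-dimethylcyclohexa-2,5-dien-1-yl]pent-4-en-1-ol | C1=C(C)CC=C(OC)[C@]1(C)[C@H](O)CCC(Br)=C | intermediate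
12 | (2S)-2-[(1R)-4-bromo-1-hydroxypent-4-en-1-yl]-2,4-dimethylcyclohex-3-en-1-one | C1=C(C)CCC(=O)[C@]1(C)[C@H](O)CCC(Br)=C | intermediate
13 | (1S,2R)-2-[(1R)-4-bromo-1-hydroxypent-4-en-1-yl]-2,4-dimethylcyclohex-3-en-1-ol (syn-1,3-diol) | C1=C(C)CC[C@H](O)[C@]1(C)[C@H](O)CCC(Br)=C | intermediate
14 | diacetate of 13 ((2R)-acetoxy and 14α-acetoxy) | C1=C(C)CC[C@H](OC(C)=O)[C@]1(C)[C@H](OC(C)=O)CCC(Br)=C | intermediate
15 | C12 enone: 2-methylcyclohex-2-enone with 14α-OAc, 1β-Me and 1α-[(1R)-1-acetoxy-4-bromopent-4-enyl] | C1=C(C)C(=O)C[C@H](OC(C)=O)[C@]1(C)[C@H](OC(C)=O)CCC(Br)=C | intermediate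
16 | trimethylsilyl enol ether (C11=C12) of the conjugate adduct, 10β-CH2SiMe2(Oi-Pr) | CC(C)O[Si](C)(C)C[C@H]1C(C)=C(O[Si](C)(C)C)C[C@H](OC(C)=O)[C@]1(C)[C@H](OC(C)=O)CCC(Br)=C | intermediate
17 | 12-ketone with 10β-CH2SiMe2(Oi-Pr) and 11β-methyl | CC(C)O[Si](C)(C)C[C@H]1[C@@H](C)C(=O)C[C@H](OC(C)=O)[C@]1(C)[C@H](OC(C)=O)CCC(Br)=C | intermediate
18 | 12β-alcohol of 17 | CC(C)O[Si](C)(C)C[C@H]1[C@@H](C)[C@@H](O)C[C@H](OC(C)=O)[C@]1(C)[C@H](OC(C)=O)CCC(Br)=C | intermediate
19 | 12-O-TBS ether of 18 | CC(C)O[Si](C)(C)C[C@H]1[C@@H](C)[C@@H](O[Si](C)(C)C(C)(C)C)C[C@H](OC(C)=O)[C@]1(C)[C@H](OC(C)=O)CCC(Br)=C | intermediate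
20 | C9 primary alcohol (10β-CH2OH), bromoalkene chain | OC[C@H]1[C@@H](C)[C@@H](O[Si](C)(C)C(C)(C)C)C[C@H](OC(C)=O)[C@]1(C)[C@H](OC(C)=O)CCC(Br)=C | intermediate
21 | C9 primary alcohol with methyl 2-substituted acrylate chain | OC[C@H]1[C@@H](C)[C@@H](O[Si](C)(C)C(C)(C)C)C[C@H](OC(C)=O)[C@]1(C)[C@H](OC(C)=O)CCC(=C)C(=O)OC | intermediate
22 | C9 aldehyde with acrylate chain | O=C[C@H]1[C@@H](C)[C@@H](O[Si](C)(C)C(C)(C)C)C[C@H](OC(C)=O)[C@]1(C)[C@H](OC(C)=O)CCC(=C)C(=O)OC | intermediate
23 | methyl (2S)-2-hydroxybut-3-enoate | C=C[C@H](O)C(=O)OC | starting material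
24 | 2-bromopropanoyl bromide | CC(Br)C(Br)=O | starting material
25 | methyl (2S)-2-[(2-bromopropanoyl)oxy]but-3-enoate | C=C[C@H](OC(=O)C(C)Br)C(=O)OC | intermediate
26 | (5S)-4-hydroxy-3-methyl-5-vinylfuran-2(5H)-one | C=C[C@@H]1OC(=O)C(C)=C1O | intermediate
27 | (2S)-4-methyl-5-oxo-2-vinyl-2,5-dihydrofuran-3-yl trifluoromethanesulfonate | C=C[C@@H]1OC(=O)C(C)=C1OS(=O)(=O)C(F)(F)F | intermediate
28 | (9R)-carbinol: butenolide C8 bonded to C9; acrylate and vinyl termini | C=C[C@@H]1OC(=O)C(C)=C1[C@H](O)[C@H]2[C@@H](C)[C@@H](O[Si](C)(C)C(C)(C)C)C[C@H](OC(C)=O)[C@]2(C)[C@H](OC(C)=O)CCC(=C)C(=O)OC | intermediate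
29 | 8,17-epoxy lactone (epoxide cis to the C7 vinyl group) | C=C[C@@H]1OC(=O)[C@@]3(C)[C@@]1(O3)[C@H](O)[C@H]2[C@@H](C)[C@@H](O[Si](C)(C)C(C)(C)C)C[C@H](OC(C)=O)[C@]2(C)[C@H](OC(C)=O)CCC(=C)C(=O)OC | intermediate
30 | 8,9-diol lactone (8-OH tertiary, (17R)-methyl) | C=C[C@@H]1OC(=O)[C@H](C)[C@@]1(O)[C@H](O)[C@H]2[C@@H](C)[C@@H](O[Si](C)(C)C(C)(C)C)C[C@H](OC(C)=O)[C@]2(C)[C@H](OC(C)=O)CCC(=C)C(=O)OC | intermediate
31 | 2,9,14-triacetate diene (8-OH free, 12-OTBS) | C=C[C@@H]1OC(=O)[C@H](C)[C@@]1(O)[C@H](OC(C)=O)[C@H]2[C@@H](C)[C@@H](O[Si](C)(C)C(C)(C)C)C[C@H](OC(C)=O)[C@]2(C)[C@H](OC(C)=O)CCC(=C)C(=O)OC | intermediate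
32 | 12-O-TBS ether of the target (ten-membered ring closed) | COC(=O)/C1=C/[C@@H]2OC(=O)[C@H](C)[C@@]2(O)[C@H](OC(C)=O)[C@H]2[C@@H](C)[C@@H](O[Si](C)(C)C(C)(C)C)C[C@H](OC(C)=O)[C@]2(C)[C@H](OC(C)=O)CC1 | intermediate
33 | CNP0233742.2 (1S,2R,5E,7S,8S,9R,10S,11R,12S,14S,17R) | COC(=O)/C1=C/[C@@H]2OC(=O)[C@H](C)[C@@]2(O)[C@H](OC(C)=O)[C@H]2[C@@H](C)[C@@H](O)C[C@H](OC(C)=O)[C@]2(C)[C@H](OC(C)=O)CC1 | target

**Totals**
Total step count: 22. Longest linear sequence: 19 (steps 1–13 and 17–22).

**Three steps most likely to fail**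

Step 21 (ring-closing metathesis to a ten-membered ring with a trisubstituted enoate next to quaternary C8). The fallback sets out from 28 and comes back at 32. The metathesis is run one stage earlier on the planar butenolide, where C8 is sp2 and the free C9 hydroxyl can assist the ruthenium carbene, to give the macrocyclic butenolide carbinol F1. Directed epoxidation as in step 18 gives the macrocyclic 8,17-epoxide F2. Reductive opening with sodium phenylselenide (PhSeSePh, NaBH4, EtOH/AcOH), chosen because SmI2 could cleave the now γ-acyloxy enoate, gives the macrocyclic 8,9-diol F3. Acetylation as in step 20 returns to 32.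

Step 17 (Ni/Cr coupling of a hindered α-branched aldehyde; Felkin selectivity at C9 may be modest). The fallback sets out from 22 (with 27) and comes back at 28, replacing carbonyl addition by acylation and reagent-controlled reduction. Pinnick oxidation of 22 (NaClO2, NaH2PO4, 2-methylbut-2-ene) gives the C9 carboxylic acid F4, and (COCl)2 converts it into the acid chloride F5. Triflate 27 is converted with Me3SnSnMe3, Pd(PPh3)4 and LiCl into the vinylstannane F6. Stille acylation of F5 with F6 (Pd(PPh3)4, toluene, 60 °C) gives the C9 ketone F7. Reduction with 2-methyl-CBS-oxazaborolidine (the antipode that furnishes the (9R)-carbinol) and catecholborane (butenolide as the large group) gives 28.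

Step 9 (conjugate addition next to a quaternary centre, facial selectivity, kinetic C11 protonation, β-acetoxy ketone). The fallback sets out from 15 and comes back at 22, using a radical formyl-anion equivalent in place of the organocopper reagent. Decatungstate photocatalysis ((Bu4N)4W10O32, 365 nm, 1,3-dioxolane/MeCN) adds the nucleophilic 1,3-dioxolan-2-yl radical to C10 on the β-face, with back-hydrogen transfer to C11 anti to the new group, giving the acetal ketone F8. NaBH4 gives the 12β-alcohol F9, and TBSOTf with 2,6-lutidine gives the silyl ether F10. Methoxycarbonylation as in step 12 gives the acrylate acetal F11. Mild acetal hydrolysis (PPTS, acetone/water) gives aldehyde 22.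

**Further compounds**
F1 | step 21 | macrocyclic butenolide carbinol (ring closed, 9-OH, 12-OTBS) | COC(=O)/C1=C/[C@@H]2OC(=O)C(C)=C2[C@H](O)[C@H]2[C@@H](C)[C@@H](O[Si](C)(C)C(C)(C)C)C[C@H](OC(C)=O)[C@]2(C)[C@H](OC(C)=O)CC1
F2 | step 21 | macrocyclic 8,17-epoxide | COC(=O)/C1=C/[C@@H]2OC(=O)[C@@]3(C)[C@@]2(O3)[C@H](O)[C@H]2[C@@H](C)[C@@H](O[Si](C)(C)C(C)(C)C)C[C@H](OC(C)=O)[C@]2(C)[C@H](OC(C)=O)CC1
F3 | step 21 | macrocyclic 8,9-diol | COC(=O)/C1=C/[C@@H]2OC(=O)[C@H](C)[C@@]2(O)[C@H](O)[C@H]2[C@@H](C)[C@@H](O[Si](C)(C)C(C)(C)C)C[C@H](OC(C)=O)[C@]2(C)[C@H](OC(C)=O)CC1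
F4 | step 17 | C9 carboxylic acid | OC(=O)[C@H]1[C@@H](C)[C@@H](O[Si](C)(C)C(C)(C)C)C[C@H](OC(C)=O)[C@]1(C)[C@H](OC(C)=O)CCC(=C)C(=O)OC
F5 | step 17 | C9 acid chloride | ClC(=O)[C@H]1[C@@H](C)[C@@H](O[Si](C)(C)C(C)(C)C)C[C@H](OC(C)=O)[C@]1(C)[C@H](OC(C)=O)CCC(=C)C(=O)OC
F6 | step 17 | (5S)-3-methyl-4-(trimethylstannyl)-5-vinylfuran-2(5H)-one | C=C[C@@H]1OC(=O)C(C)=C1[Sn](C)(C)C
F7 | step 17 | C9 ketone (4-acylbutenolide) | C=C[C@@H]1OC(=O)C(C)=C1C(=O)[C@H]2[C@@H](C)[C@@H](O[Si](C)(C)C(C)(C)C)C[C@H](OC(C)=O)[C@]2(C)[C@H](OC(C)=O)CCC(=C)C(=O)OC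
F8 | step 9 | 12-ketone with 10β-(1,3-dioxolan-2-yl) and 11β-methyl | C1COC(O1)[C@H]2[C@@H](C)C(=O)C[C@H](OC(C)=O)[C@]2(C)[C@H](OC(C)=O)CCC(Br)=C
F9 | step 9 | 12β-alcohol of F8 | C1COC(O1)[C@H]2[C@@H](C)[C@@H](O)C[C@H](OC(C)=O)[C@]2(C)[C@H](OC(C)=O)CCC(Br)=C
F10 | step 9 | 12-O-TBS ether of F9 | C1COC(O1)[C@H]2[C@@H](C)[C@@H](O[Si](C)(C)C(C)(C)C)C[C@H](OC(C)=O)[C@]2(C)[C@H](OC(C)=O)CCC(Br)=C
F11 | step 9 | acrylate acetal | C1COC(O1)[C@H]2[C@@H](C)[C@@H](O[Si](C)(C)C(C)(C)C)C[C@H](OC(C)=O)[C@]2(C)[C@H](OC(C)=O)CCC(=C)C(=O)OC
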